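**Plan**

1. Retrosynthesis: the phenols come from MOM ethers, the C8 and C8' methyl groups from CH2OH arms, and C7'–H from C7'–OH. Ring B is then cut at C7–C8 and C7'–C8' in one retro-[4+2] into a hydroxy-o-quinodimethane and a chiral butenolide. Last, the C7'–C2 bond of the diaryl ketone behind that diene is cut into an aryllithium and an aldehyde.
2. Enabling feature: ring B (C1, C2, C7', C8', C8, C7) is a cyclohexene fused to arene ring A, with the benzylic carbons C7 and C7' ortho to each other. C7' carries two aryl groups, so one oxidation level up it is the carbonyl of a benzophenone whose ortho methyl is C7, and light turns exactly this pair into the diene.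
3. Forward: a ring A bromide and a ring C aldehyde give the 2-methylbenzophenone. Photoenolisation/Diels–Alder with (5R)-5-menthyloxyfuran-2(5H)-one closes ring B, carrying a temporary cis-fused lactone ring. LiAlH4 reduction, hydrogenolysis of C7'–OH, two CH2OH-to-CH3 conversions and MOM removal finish the route.
4. Stereochemistry: all three stereocentres arise in the cycloaddition. C8/C8' are cis from the ring alkene of the butenolide, C7' (aryl trans to C8') from the OH-outward/aryl-inward dienol reacting endo, and the absolute sense from the menthyloxy acetal carbon. The C7'–OH is later exchanged for H with retention.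

Key step: step 7

Remark: lignan locants are used in the discussion (ring A = fused arene C1–C6 with C1 on C7 and C2 on C7'; ring C = pendant aryl ring); compound names use systematic locants.

**Route**

Step 1
Reactants: 1 2,6-dimethoxy-4-methylphenol
Product: 2 1,3-dimethoxy-2-(methoxymethoxy)-5-methylbenzene
Conditions: MOMCl, iPr2NEt, CH2Cl2, 0 °C to rt
Reagents that add atoms: chloromethyl methyl ether (MOMCl), COCCl
Why: Williamson-type O-alkylation of the phenol with MOMCl should mask the ring A hydroxyl as an acetal ether that tolerates organolithium, hydride, light and Ni/H2 and leaves under mild acid in step 12.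

Step 2
Reactants: 2 1,3-dimethoxy-2-(methoxymethoxy)-5-methylbenzene
Product: 3 2-bromo-3,5-dimethoxy-4-(methoxymethoxy)-1-methylbenzene
Conditions: NBS (1 equiv), MeCN, 0 °C to rt, dark
Reagents that add atoms: N-bromosuccinimide (NBS), O=C1CCC(=O)N1Br
Why: Electrophilic aromatic bromination can only attack the two equivalent free positions of 2, each ortho to the methyl group, ortho to one methoxy group and para to the other, so one equivalent of NBS should give the single monobromide.

Step 3
Reactants: 4 vanillin (4-hydroxy-3-methoxybenzaldehyde)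
Product: 5 3-methoxy-4-(methoxymethoxy)benzaldehyde
Conditions: MOMCl, iPr2NEt, CH2Cl2, 0 °C to rt
Reagents that add atoms: chloromethyl methyl ether (MOMCl), COCCl
Why: The same Williamson-type O-alkylation protects the ring C phenol so that it quenches neither the aryllithium of step 4 nor the triplet ketone of step 7.

Step 4
Reactants: 3 2-bromo-3,5-dimethoxy-4-(methoxymethoxy)-1-methylbenzene; 5 3-methoxy-4-(methoxymethoxy)benzaldehyde
Product: 7 rac-[2,4-dimethoxy-3-(methoxymethoxy)-6-methylphenyl][3-methoxy-4-(methoxymethoxy)phenyl]methanol, via aryllithium 6 (not isolated)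
Conditions: n-BuLi, THF, −78 °C; then 5, −78 to 0 °C; H2O
Reagents that add atoms: none
Why: Bromine–lithium exchange followed by 1,2-addition of the aryllithium to the aldehyde joins ring A to the future C7', and the new carbinol stereocentre is formed as a racemate that is erased by the oxidation in step 5.

Step 5
Reactants: 7 rac-[2,4-dimethoxy-3-(methoxymethoxy)-6-methylphenyl][3-methoxy-4-(methoxymethoxy)phenyl]methanol
Product: 8 [2,4-dimethoxy-3-(methoxymethoxy)-6-methylphenyl][3-methoxy-4-(methoxymethoxy)phenyl]methanone
Conditions: MnO2 (activated, excess), CH2Cl2, rt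
Reagents that add atoms: none
Why: Oxidation of the doubly benzylic secondary alcohol with MnO2 under neutral conditions should give the 2-methylbenzophenone without harm to the acid-labile MOM ethers.

Step 6
Reactants: 9 5-hydroxyfuran-2(5H)-one; 10 (−)-menthol, (1R,2S,5R)-5-methyl-2-(propan-2-yl)cyclohexan-1-ol
Product: 11 (5R)-5-{[(1R,2S,5R)-5-methyl-2-(propan-2-yl)cyclohexyl]oxy}furan-2(5H)-one
Conditions: TsOH (cat.), toluene, reflux with azeotropic removal of water; crystallisation from hexane, mother liquor re-equilibrated with acid and recrystallised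
Reagents that add atoms: none
Why: Acid-catalysed acetalisation of the pseudo-acid with menthol gives both C5 epimers, which interconvert through the ring oxocarbenium ion, so that crystallisation of the less soluble 5R epimer with re-equilibration of the mother liquor (a crystallisation-induced diastereomer transformation) should deliver the single acetal.

Step 7
Reactants: 8 [2,4-dimethoxy-3-(methoxymethoxy)-6-methylphenyl][3-methoxy-4-(methoxymethoxy)phenyl]methanone; 11 (5R)-5-{[(1R,2S,5R)-5-methyl-2-(propan-2-yl)cyclohexyl]oxy}furan-2(5H)-one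
Product: 13 (3R,3aR,9S,9aR)-9-hydroxy-6,8-dimethoxy-7-(methoxymethoxy)-9-[3-methoxy-4-(methoxymethoxy)phenyl]-3-{[(1R,2S,5R)-5-methyl-2-(propan-2-yl)cyclohexyl]oxy}-3a,4,9,9a-tetrahydronaphtho[2,3-c]furan-1(3H)-one, via hydroxy-o-quinodimethane 12 (not isolated)
Conditions: hν (365 nm), degassed benzene, 20 °C, 11 (2 equiv)
Reagents that add atoms: none
Why: The n,π* triplet of 8 abstracts hydrogen from its ortho methyl (the future C7) in a 1,5-shift, and the biradical relaxes to the hydroxy-o-quinodimethane 12 with OH outward (next to the C3 methoxy of ring A) and the ring C aryl inward, the OH-inward isomer merely reverting to 8. The closest known reaction type is the photoenolisation/Diels–Alder reaction of 2-methylbenzophenones with electron-poor alkenes, here joined to the use of a 5-alkoxyfuran-2(5H)-one as a chiral cis-dienophile. Ring B is closed by a concerted suprafacial [4+2] cycloaddition that makes C7–C8 and C7'–C8' together and returns aromaticity to ring A, the lactone arriving as a cis-fused temporary ring. C8 and C8' are cis because both come from the ring alkene of the butenolide, C7' is set by the endo transition state, which puts the lactone carbonyl on the side of the outward OH so that the aryl group ends trans to the C8' substituent, and the absolute sense of all three is set by addition to the furanone face anti to the menthyloxy group. The step needs ortho regiochemistry (CH2 terminus to the β-carbon, carbinol carbon to the α-carbon of the butenolide), because regiochemistry and face together fix the absolute configuration, and the polarity of the 1-hydroxydiene plus the lower hindrance of the CH2 terminus beside the acetal carbon should secure it. Hydrogen abstraction from the ortho methyl should outrun abstraction from the neighbouring methoxy group, and the adduct no longer absorbs at 365 nm.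

Step 8
Reactants: 13 (3R,3aR,9S,9aR)-9-hydroxy-6,8-dimethoxy-7-(methoxymethoxy)-9-[3-methoxy-4-(methoxymethoxy)phenyl]-3-{[(1R,2S,5R)-5-methyl-2-(propan-2-yl)cyclohexyl]oxy}-3a,4,9,9a-tetrahydronaphtho[2,3-c]furan-1(3H)-one
Product: 14 (1S,2S,3R)-2,3-bis(hydroxymethyl)-6,8-dimethoxy-7-(methoxymethoxy)-1-[3-methoxy-4-(methoxymethoxy)phenyl]-1,2,3,4-tetrahydronaphthalen-1-ol
Conditions: LiAlH4, THF, −20 to 0 °C; aqueous NaOH work-up
Reagents that add atoms: none
Why: Reduction with LiAlH4 (ester to alcohol) opens the lactone, releases menthoxide from the resulting hemiacetal and reduces both carbonyl carbons to CH2OH, so that the two helper oxygens sit on the future methyl carbons and no stereocentre is touched.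

Step 9
Reactants: 14 (1S,2S,3R)-2,3-bis(hydroxymethyl)-6,8-dimethoxy-7-(methoxymethoxy)-1-[3-methoxy-4-(methoxymethoxy)phenyl]-1,2,3,4-tetrahydronaphthalen-1-ol
Product: 15 [(1R,2S,3R)-6,8-dimethoxy-7-(methoxymethoxy)-1-[3-methoxy-4-(methoxymethoxy)phenyl]-1,2,3,4-tetrahydronaphthalene-2,3-diyl]dimethanol
Conditions: Raney Ni (W-2 grade), H2 (1 atm), EtOH, 50 °C
Reagents that add atoms: none
Why: Hydrogenolysis of a benzylic C–O bond over Raney Ni, which is known to run with retention because hydrogen arrives from the metal surface on the side from which the surface-bound oxygen departs, should replace the tertiary doubly benzylic OH by H on the face of the two CH2OH groups (which bind the same face to the metal) and thus leave the aryl ring trans to C8'.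

Step 10
Reactants: 15 [(1R,2S,3R)-6,8-dimethoxy-7-(methoxymethoxy)-1-[3-methoxy-4-(methoxymethoxy)phenyl]-1,2,3,4-tetrahydronaphthalene-2,3-diyl]dimethanol
Product: 16 [(1R,2S,3R)-6,8-dimethoxy-7-(methoxymethoxy)-1-[3-methoxy-4-(methoxymethoxy)phenyl]-1,2,3,4-tetrahydronaphthalene-2,3-diyl]bis(methylene) dimethanesulfonate
Conditions: MsCl (2.5 equiv), Et3N, CH2Cl2, −10 °C
Reagents that add atoms: methanesulfonyl chloride (MsCl), CS(=O)(=O)Cl
Why: Sulfonylation of the two primary alcohols through the sulfene formed from MsCl and Et3N is fast at low temperature, so both hydroxyls should be activated before either can displace the other to a cyclic ether.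

Step 11
Reactants: 16 [(1R,2S,3R)-6,8-dimethoxy-7-(methoxymethoxy)-1-[3-methoxy-4-(methoxymethoxy)phenyl]-1,2,3,4-tetrahydronaphthalene-2,3-diyl]bis(methylene) dimethanesulfonate
Product: 17 (1R,2R,3R)-6,8-dimethoxy-7-(methoxymethoxy)-1-[3-methoxy-4-(methoxymethoxy)phenyl]-2,3-dimethyl-1,2,3,4-tetrahydronaphthalene
Conditions: LiEt3BH, THF, 0 °C to rt
Reagents that add atoms: none
Why: Hydride displacement (SN2) of the two primary mesylates by LiEt3BH, the standard reductive deoxygenation of sulfonates, should turn both arms into the C8 and C8' methyl groups with the stereocentres untouched.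

Step 12
Reactants: 17 (1R,2R,3R)-6,8-dimethoxy-7-(methoxymethoxy)-1-[3-methoxy-4-(methoxymethoxy)phenyl]-2,3-dimethyl-1,2,3,4-tetrahydronaphthalene
Product: 18 (−)-(7'R,8R,8'R)-4,4'-dihydroxy-3,3',5-trimethoxy-2,7'-cyclolignan
Conditions: HCl (conc., 3 equiv), MeOH, 50 °C
Reagents that add atoms: none
Why: Acid-catalysed acetal exchange with methanol should remove both MOM groups as dimethoxymethane, while the aryl methyl ethers and the three carbon stereocentres are inert, to give the target.

**Compound list**

1 | 2,6-dimethoxy-4-methylphenol | COc1cc(C)cc(OC)c1O | starting material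
2 | 1,3-dimethoxy-2-(methoxymethoxy)-5-methylbenzene | COCOc1c(OC)cc(C)cc1OC | intermediate
3 | 2-bromo-3,5-dimethoxy-4-(methoxymethoxy)-1-methylbenzene | COCOc1c(OC)cc(C)c(Br)c1OC | intermediate
4 | vanillin (4-hydroxy-3-methoxybenzaldehyde) | COc1cc(C=O)ccc1O | starting material
5 | 3-methoxy-4-(methoxymethoxy)benzaldehyde | COCOc1ccc(C=O)cc1OC | intermediate
6 | [2,4-dimethoxy-3-(methoxymethoxy)-6-methylphenyl]lithium (not isolated) | [Li]c1c(C)cc(OC)c(OCOC)c1OC | intermediate
7 | rac-[2,4-dimethoxy-3-(methoxymethoxy)-6-methylphenyl][3-methoxy-4-(methoxymethoxy)phenyl]methanol | COCOc1ccc(cc1OC)C(O)c1c(C)cc(OC)c(OCOC)c1OC | intermediate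
8 | [2,4-dimethoxy-3-(methoxymethoxy)-6-methylphenyl][3-methoxy-4-(methoxymethoxy)phenyl]methanone | COCOc1ccc(cc1OC)C(=O)c1c(C)cc(OC)c(OCOC)c1OC | intermediate
9 | 5-hydroxyfuran-2(5H)-one | OC1OC(=O)C=C1 | starting material
10 | (−)-menthol, (1R,2S,5R)-5-methyl-2-(propan-2-yl)cyclohexan-1-ol | CC(C)[C@@H]1CC[C@@H](C)C[C@H]1O | starting material
11 | (5R)-5-{[(1R,2S,5R)-5-methyl-2-(propan-2-yl)cyclohexyl]oxy}furan-2(5H)-one | CC(C)[C@@H]1CC[C@@H](C)C[C@H]1O[C@H]2C=CC(=O)O2 | intermediate
12 | (Z)-[2,4-dimethoxy-3-(methoxymethoxy)-6-methylidenecyclohexa-2,4-dien-1-ylidene][3-methoxy-4-(methoxymethoxy)phenyl]methanol, OH outward (syn to the methoxy-bearing ring carbon), aryl inward (not isolated) | C=C1C=C(OC)C(OCOC)=C(OC)/C1=C(\O)c1ccc(OCOC)c(OC)c1 | intermediate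
13 | (3R,3aR,9S,9aR)-9-hydroxy-6,8-dimethoxy-7-(methoxymethoxy)-9-[3-methoxy-4-(methoxymethoxy)phenyl]-3-{[(1R,2S,5R)-5-methyl-2-(propan-2-yl)cyclohexyl]oxy}-3a,4,9,9a-tetrahydronaphtho[2,3-c]furan-1(3H)-one (OH cis to the lactone ring, aryl trans) | COc1cc(ccc1OCOC)[C@]2(O)c3c(cc(OC)c(OCOC)c3OC)C[C@@H]4[C@H]2C(=O)O[C@H]4O[C@@H]5C[C@H](C)CC[C@H]5C(C)C | intermediate
14 | (1S,2S,3R)-2,3-bis(hydroxymethyl)-6,8-dimethoxy-7-(methoxymethoxy)-1-[3-methoxy-4-(methoxymethoxy)phenyl]-1,2,3,4-tetrahydronaphthalen-1-ol | COc1cc(ccc1OCOC)[C@]2(O)c3c(cc(OC)c(OCOC)c3OC)C[C@@H](CO)[C@H]2CO | intermediate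
15 | [(1R,2S,3R)-6,8-dimethoxy-7-(methoxymethoxy)-1-[3-methoxy-4-(methoxymethoxy)phenyl]-1,2,3,4-tetrahydronaphthalene-2,3-diyl]dimethanol | COc1cc(ccc1OCOC)[C@@H]2c3c(cc(OC)c(OCOC)c3OC)C[C@@H](CO)[C@H]2CO | intermediate
16 | [(1R,2S,3R)-6,8-dimethoxy-7-(methoxymethoxy)-1-[3-methoxy-4-(methoxymethoxy)phenyl]-1,2,3,4-tetrahydronaphthalene-2,3-diyl]bis(methylene) dimethanesulfonate | COc1cc(ccc1OCOC)[C@@H]2c3c(cc(OC)c(OCOC)c3OC)C[C@@H](COS(C)(=O)=O)[C@H]2COS(C)(=O)=O | intermediate
17 | (1R,2R,3R)-6,8-dimethoxy-7-(methoxymethoxy)-1-[3-methoxy-4-(methoxymethoxy)phenyl]-2,3-dimethyl-1,2,3,4-tetrahydronaphthalene | COc1cc(ccc1OCOC)[C@@H]2c3c(cc(OC)c(OCOC)c3OC)C[C@@H](C)[C@H]2C | intermediate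
18 | (−)-(7'R,8R,8'R)-4,4'-dihydroxy-3,3',5-trimethoxy-2,7'-cyclolignan | COc1cc([C@@H]2c3c(cc(OC)c(O)c3OC)C[C@@H](C)[C@H]2C)ccc1O | target

**Count**

Total step count: 12. Longest linear sequence: 10 steps (steps 1, 2, 4, 5, 7, 8, 9, 10, 11, 12).

**Steps most likely to fail**

1. Step 9. Hydrogen may be delivered to the wrong face of C7' if the surface-bound benzylic intermediate flattens before it takes up hydrogen, which would erode the retention on which the aryl/C8' trans relationship depends. The fallback sets out from triol 14 and returns at diol 15. The two primary hydroxyls are silylated with iPr2SiHCl and imidazole (CH2Cl2, 0 °C; the tertiary hydroxyl is too hindered to react) to give the bis(diisopropylsilyl) ether F1. BF3·OEt2 at −78 °C should ionise the tertiary doubly benzylic C–O bond, and the Si–H of the silyl ether on the C8' arm can pass hydride to C7' through a six-membered transition state from the face that carries this arm. This is the geometry of the Lewis acid-promoted intramolecular hydrosilylation of β-silyloxy ketones, and it should give the fluorosilyl ether F2 with the new hydrogen cis to both arms. Bu4NF then removes both silicon groups and gives 15.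

2. Step 7. The dienol may revert to the ketone, or close to a four-membered ring, faster than its hindered carbinol terminus is trapped by a dienophile of moderate reactivity, so that conversion under irradiation stays low. The fallback sets out from ketone 8 and returns at adduct 13. It separates the generation of the diene from its trapping. Irradiation of 8 alone (365 nm, benzene) should let the dienol close to the benzocyclobutenol F3. Heating F3 with 11 in toluene at 110 °C in the dark reopens the four-membered ring by conrotatory electrocyclic ring opening with the hydroxyl rotating outward. This regenerates dienol 12 thermally in the presence of concentrated dienophile, and the Diels–Alder reaction then gives 13.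

3. Step 8. Once the tertiary alkoxide forms, retro-aldol cleavage of the β-hydroxy lactone (C7'–C8' bond breaking back toward ketone 8) may compete with hydride delivery to the lactone. The fallback sets out from adduct 13 and returns at diol 15, with the order of the two reductions exchanged. Hydrogenolysis over Raney Ni (H2, EtOH, 50 °C) first removes the tertiary hydroxyl with retention and gives the deoxy lactone F4, which has no β-hydroxy carbonyl unit left to fragment. LiAlH4 then reduces lactone and acetal and gives 15 directly.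

**Further compounds**

F1 | step 9 | (1S,2S,3R)-2,3-bis({[di(propan-2-yl)silyl]oxy}methyl)-6,8-dimethoxy-7-(methoxymethoxy)-1-[3-methoxy-4-(methoxymethoxy)phenyl]-1,2,3,4-tetrahydronaphthalen-1-ol | COc1cc(ccc1OCOC)[C@]2(O)c3c(cc(OC)c(OCOC)c3OC)C[C@@H](CO[SiH](C(C)C)C(C)C)[C@H]2CO[SiH](C(C)C)C(C)C
F2 | step 9 | (1R,2S,3R)-3-({[di(propan-2-yl)silyl]oxy}methyl)-2-({[fluorodi(propan-2-yl)silyl]oxy}methyl)-6,8-dimethoxy-7-(methoxymethoxy)-1-[3-methoxy-4-(methoxymethoxy)phenyl]-1,2,3,4-tetrahydronaphthalene | COc1cc(ccc1OCOC)[C@@H]2c3c(cc(OC)c(OCOC)c3OC)C[C@@H](CO[SiH](C(C)C)C(C)C)[C@H]2CO[Si](F)(C(C)C)C(C)C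
F3 | step 7 | rac-3,5-dimethoxy-4-(methoxymethoxy)-7-[3-methoxy-4-(methoxymethoxy)phenyl]bicyclo[4.2.0]octa-1,3,5-trien-7-ol | COCOc1ccc(cc1OC)C2(O)Cc3cc(OC)c(OCOC)c(OC)c23
F4 | step 8 | (3R,3aR,9R,9aS)-6,8-dimethoxy-7-(methoxymethoxy)-9-[3-methoxy-4-(methoxymethoxy)phenyl]-3-{[(1R,2S,5R)-5-methyl-2-(propan-2-yl)cyclohexyl]oxy}-3a,4,9,9a-tetrahydronaphtho[2,3-c]furan-1(3H)-one | COc1cc(ccc1OCOC)[C@@H]2c3c(cc(OC)c(OCOC)c3OC)C[C@@H]4[C@H]2C(=O)O[C@H]4O[C@@H]5C[C@H](C)CC[C@H]5C(C)C
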